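**Retrosynthetic overview**

1. Target 22 ⇐ cis-fused enone acetal 21 (cleave the tert-butyl acetal) ⇐ β-ethoxy ketone 19 (lose EtOH to unveil C2=C3) ⇐ ene-diol acetal 15 + 3-ethoxycyclobutan-1-one 16 in one Lewis acid-promoted formal [4+2] ring expansion.
2. Key disconnections are C3–C4 and C5–C6 of the cyclohexenone: the carbocycle grows from the four-membered ring of 16 (its carbons become C1, C2, C3 and C6) by insertion of the two alkene carbons of 15 (C4 and C5, carrying both oxygens and the side chain).
3. Enabling feature: C1(=O)–C6H2–C5(OH) is an aldol unit and the C2=C3 enone is a masked β-alkoxy ketone, so C6–C1–C2–C3 is the 1,4-zwitterion of a 3-alkoxycyclobutanone; the cis C4–O/C5–O pair is a 1,3-dioxole whose tert-butyl acetal carbon ties both oxygens into one ring (cis) and shields one face (4R,5S).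
4. 15 ⇐ dioxolanone 12 (reductive acetylation, elimination) ⇐ (R)-2-hydroxy acid 9 + pivalaldehyde; 9 ⇐ C18 Grignard reagent + methyl (R)-glycidate; chain ⇐ (E)-hex-3-en-1-ol + 1,12-dibromododecane.
5. Ring order: dioxolanone/dioxole ring (steps 5–7), then the carbocycle by 4 → 6 expansion (step 8); the dioxolane ring is opened last (step 10).

Key step: step 8

Remark: 3-ethoxycyclobutan-1-one (16) is taken as a purchasable building block.

**Route**

Step 1
Reactants: 1 (E)-hex-3-en-1-ol
Product: 2 (E)-1-bromohex-3-ene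
Conditions: CBr4, PPh3, CH2Cl2, 0 °C
Reagents that add atoms: carbon tetrabromide, BrC(Br)(Br)Br
Why: The Appel reaction converts the primary alcohol into the bromide under neutral conditions that leave the (E)-alkene untouched.

Step 2
Reactants: 2 (E)-1-bromohex-3-ene; 3 1,12-dibromododecane (3 equiv)
Product: 5 (E)-18-bromooctadec-3-ene, via (E)-hex-3-en-1-ylmagnesium bromide 4 (not isolated)
Conditions: Mg, THF, rt; then 3 (3 equiv), Li2CuCl4 (3 mol%), THF, −10 °C
Reagents that add atoms: none
Why: Copper-catalysed sp3–sp3 cross-coupling of a primary alkyl Grignard reagent with a primary alkyl bromide should stop at mono-substitution with excess dibromide, which is recovered by distillation.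

Step 3
Reactants: 5 (E)-18-bromooctadec-3-ene; 6 methyl (R)-oxirane-2-carboxylate (methyl (R)-glycidate)
Product: 8 methyl (2R,18E)-2-hydroxyhenicos-18-enoate, via (E)-octadec-15-en-1-ylmagnesium bromide 7 (not isolated)
Conditions: Mg, THF, 40 °C; then 6, CuI (10 mol%), THF, −40 °C; H2O
Reagents that add atoms: none
Why: Copper-catalysed Grignard opening of the glycidic ester at the unsubstituted epoxide carbon (SN2) should outrun ester addition at low temperature, and the C2 stereocentre is carried over unchanged from the commercial (R)-epoxide.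

Step 4
Reactants: 8 methyl (2R,18E)-2-hydroxyhenicos-18-enoate
Product: 9 (2R,18E)-2-hydroxyhenicos-18-enoic acid
Conditions: LiOH, THF/H2O, 0 °C → rt; then 1 M HCl
Reagents that add atoms: lithium hydroxide, [Li+].[OH-]
Why: Ester saponification by acyl–oxygen cleavage at low temperature should not touch the α-stereocentre.

Step 5
Reactants: 9 (2R,18E)-2-hydroxyhenicos-18-enoic acid; 10 pivalaldehyde
Product: 12 (2R,5R)-2-tert-butyl-5-[(E)-nonadec-16-en-1-yl]-1,3-dioxolan-4-one, via bis(trimethylsilyl) derivative 11 (not isolated)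
Conditions: TMSCl, Et3N, CH2Cl2, 0 °C, filtration; then 10, TMSOTf (5 mol%), CH2Cl2, −78 °C
Reagents that add atoms: none
Why: Silyl triflate-catalysed acetalisation of a bis-silylated α-hydroxy acid with an aldehyde is a known entry to cis-2,5-disubstituted 1,3-dioxolan-4-ones, so the C5 centre should direct the new acetal carbon to the cis (2R) configuration, and any trans isomer, which would lead into the enantiomeric series, is removed by chromatography.

Step 6
Reactants: 12 (2R,5R)-2-tert-butyl-5-[(E)-nonadec-16-en-1-yl]-1,3-dioxolan-4-one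
Product: 14 (2R,5R)-2-tert-butyl-5-[(E)-nonadec-16-en-1-yl]-1,3-dioxolan-4-yl acetate (C4 epimers), via diisobutylaluminium hemiacetal alkoxide 13 (not isolated)
Conditions: DIBAL-H, CH2Cl2, −78 °C; then pyridine, DMAP, Ac2O, −78 °C → rt
Reagents that add atoms: acetic anhydride, CC(=O)OC(C)=O
Why: Reductive acetylation traps the tetrahedral aluminium hemiacetal from hydride addition to the lactone in situ, which avoids the free lactol (prone to lose pivalaldehyde) and leaves the acetal carbon untouched.

Step 7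
Reactants: 14 (2R,5R)-2-tert-butyl-5-[(E)-nonadec-16-en-1-yl]-1,3-dioxolan-4-yl acetate
Product: 15 (S)-2-tert-butyl-4-[(E)-nonadec-16-en-1-yl]-1,3-dioxole
Conditions: TMSOTf, iPr2NEt, CH2Cl2, 0 °C → rt
Reagents that add atoms: none
Why: Ionisation of the α-acetoxy ether to the cyclic oxocarbenium ion and deprotonation at C5 by the hindered amine (the known silyl triflate/amine conversion of acetals and α-acyloxy ethers into enol ethers) should give the ene-diol acetal, in which the sacrificial C5 centre is gone and the acetal carbon (S by the priority change) is the only stereocentre.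

Step 8
Reactants: 15 (S)-2-tert-butyl-4-[(E)-nonadec-16-en-1-yl]-1,3-dioxole; 16 3-ethoxycyclobutan-1-one (1.5 equiv)
Product: 19 (2S,3aS,7aR)-2-tert-butyl-7-ethoxy-3a-[(E)-nonadec-16-en-1-yl]tetrahydro-1,3-benzodioxol-5(4H)-one (C7 epimers), via ring-opened aluminium enolate oxocarbenium zwitterion 17 (not isolated), via dioxolanylium aluminium enolate 18 (not isolated)
Conditions: EtAlCl2 (1.5 equiv), 2,6-di-tert-butylpyridine (0.2 equiv), CH2Cl2, −78 °C; aq. NaHCO3
Reagents that add atoms: none
Why: Proposed new method: EtAlCl2 binds the ketone of 16 and the strained C2–C3 bond, pushed by the ethoxy lone pair, heterolyses to the 1,4-zwitterion 17 (aluminium enolate plus O-ethyl oxocarbenium ion), as in the Lewis acid-promoted formal [4+2] cycloadditions of 3-alkoxycyclobutanones with silyl enol ethers and allylsilanes, which are the closest known reaction type; a cyclic ene-diol acetal has not been used as the two-carbon partner. The unsubstituted alkene carbon of 15 adds to the oxocarbenium carbon (Mukaiyama/Prins type) to give the tertiary dioxolanylium ion 18, and the tethered aluminium enolate closes the six-membered carbocycle by a 6-(enolendo)-exo-trig aldol-type attack on that cation, so the four-membered ring is enlarged by the two alkene carbons. The C7a stereocentre is set in the first C–C bond formation by approach of the electrophile to the dioxole face anti to the tert-butyl group on the acetal carbon (1,3-induction as in 2-tert-butyl-1,3-dioxolan-4-one enolates), and the C3a stereocentre is set in the ring closure, which can only deliver the cis-fused bicycle, that is the cis-diol with the acetal as tether. The C7 ethoxy centre forms without control and is removed in step 9. The step needs attack through the CH terminus of 15 (secured by formation of the more substituted, oxygen-stabilised cation), chemoselectivity over the remote (E)-alkene (secured by the much higher nucleophilicity of the ene-diol ether) and C-cyclisation rather than proton loss from 18 (favoured by the intramolecular enolate and the low temperature).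

Step 9
Reactants: 19 (2S,3aS,7aR)-2-tert-butyl-7-ethoxy-3a-[(E)-nonadec-16-en-1-yl]tetrahydro-1,3-benzodioxol-5(4H)-one
Product: 21 (2S,3aS,7aR)-2-tert-butyl-3a-[(E)-nonadec-16-en-1-yl]-3a,7a-dihydro-1,3-benzodioxol-5(4H)-one, via kinetic trimethylsilyl enol ether 20 (not isolated)
Conditions: LDA, TMSCl (in situ quench), THF, −78 °C; solvent switch; TMSOTf (10 mol%), CH2Cl2, −78 °C
Reagents that add atoms: none
Why: Kinetic deprotonation by the bulky amide at C6 (the α-methylene not flanked by the quaternary C3a) with in situ silylation fixes the enol ether towards C7, and Lewis acid ionisation of the now allylic ethoxy group (vinylogous β-elimination, as for 3-alkoxy silyl enol ethers from siloxydiene cycloadditions) should give the enone without free base or protic acid, either of which could expel the acetal oxygen at C3a.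

Step 10
Reactants: 21 (2S,3aS,7aR)-2-tert-butyl-3a-[(E)-nonadec-16-en-1-yl]-3a,7a-dihydro-1,3-benzodioxol-5(4H)-one
Product: 22 (4R,5S)-4,5-dihydroxy-5-[(E)-nonadec-16-en-1-yl]cyclohex-2-en-1-one (target)
Conditions: BCl3, CH2Cl2, −78 °C; then MeOH, −78 → 0 °C; aq. NaHCO3
Reagents that add atoms: none
Why: Lewis acid cleavage of the hindered aldehyde acetal through the boron-bound α-chloro ether, followed by methanolysis at low temperature, should free the cis-diol without the warm protic acid that would dehydrate the β-hydroxy enone, and neither ring stereocentre is touched.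

**Compound list**

1 | (E)-hex-3-en-1-ol | CC/C=C/CCO | starting material
2 | (E)-1-bromohex-3-ene | CC/C=C/CCBr | intermediate
3 | 1,12-dibromododecane | BrCCCCCCCCCCCCBr | starting material
4 | (E)-hex-3-en-1-ylmagnesium bromide | CC/C=C/CC[Mg]Br | intermediate
5 | (E)-18-bromooctadec-3-ene | CC/C=C/CCCCCCCCCCCCCCBr | intermediate
6 | methyl (R)-oxirane-2-carboxylate | COC(=O)[C@H]1CO1 | starting material
7 | (E)-octadec-15-en-1-ylmagnesium bromide | CC/C=C/CCCCCCCCCCCCCC[Mg]Br | intermediate
8 | methyl (2R,18E)-2-hydroxyhenicos-18-enoate | CC/C=C/CCCCCCCCCCCCCCC[C@@H](O)C(=O)OC | intermediate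
9 | (2R,18E)-2-hydroxyhenicos-18-enoic acid | CC/C=C/CCCCCCCCCCCCCCC[C@@H](O)C(=O)O | intermediate
10 | pivalaldehyde (2,2-dimethylpropanal) | CC(C)(C)C=O | starting material
11 | trimethylsilyl (2R,18E)-2-(trimethylsilyloxy)henicos-18-enoate | CC/C=C/CCCCCCCCCCCCCCC[C@@H](O[Si](C)(C)C)C(=O)O[Si](C)(C)C | intermediate
12 | (2R,5R)-2-tert-butyl-5-[(E)-nonadec-16-en-1-yl]-1,3-dioxolan-4-one (cis) | CC/C=C/CCCCCCCCCCCCCCC[C@H]1O[C@@H](C(C)(C)C)OC1=O | intermediate
13 | diisobutylaluminium alkoxide of (2R,5R)-2-tert-butyl-5-[(E)-nonadec-16-en-1-yl]-1,3-dioxolan-4-ol | CC/C=C/CCCCCCCCCCCCCCC[C@H]1O[C@@H](C(C)(C)C)OC1O[Al](CC(C)C)CC(C)C | intermediate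
14 | (2R,5R)-2-tert-butyl-5-[(E)-nonadec-16-en-1-yl]-1,3-dioxolan-4-yl acetate (C4 epimers) | CC/C=C/CCCCCCCCCCCCCCC[C@H]1O[C@@H](C(C)(C)C)OC1OC(C)=O | intermediate
15 | (S)-2-tert-butyl-4-[(E)-nonadec-16-en-1-yl]-1,3-dioxole | CC/C=C/CCCCCCCCCCCCCCCC1=CO[C@H](C(C)(C)C)O1 | intermediate
16 | 3-ethoxycyclobutan-1-one | CCOC1CC(=O)C1 | starting material
17 | 1,4-zwitterion CH2=C(O–AlEtCl2)–CH2–CH=O(+)Et (dichloro(ethyl)aluminate enolate with O-ethyl oxocarbenium ion) | C=C(O[Al-](Cl)(Cl)CC)CC=[O+]CC | intermediate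
18 | cyclic oxocarbenium ion: (2S,4R)-2-tert-butyl-5-[(E)-nonadec-16-en-1-yl]-1,3-dioxolan-5-ylium carrying at C4 the 1-ethoxy-3-(dichloro(ethyl)aluminato-oxy)but-3-en-1-yl chain | CC/C=C/CCCCCCCCCCCCCCCC1=[O+][C@@H](C(C)(C)C)O[C@@H]1C(OCC)CC(=C)O[Al-](Cl)(Cl)CC | intermediate
19 | (2S,3aS,7aR)-2-tert-butyl-7-ethoxy-3a-[(E)-nonadec-16-en-1-yl]tetrahydro-1,3-benzodioxol-5(4H)-one (cis-fused, C7 epimers) | CC/C=C/CCCCCCCCCCCCCCC[C@]1(O2)CC(=O)CC(OCC)[C@H]1O[C@@H]2C(C)(C)C | intermediate
20 | (2S,3aS,7aR)-2-tert-butyl-7-ethoxy-3a-[(E)-nonadec-16-en-1-yl]-5-(trimethylsilyloxy)-3a,4,7,7a-tetrahydro-1,3-benzodioxole | CC/C=C/CCCCCCCCCCCCCCC[C@]1(O2)CC(O[Si](C)(C)C)=CC(OCC)[C@H]1O[C@@H]2C(C)(C)C | intermediate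
21 | (2S,3aS,7aR)-2-tert-butyl-3a-[(E)-nonadec-16-en-1-yl]-3a,7a-dihydro-1,3-benzodioxol-5(4H)-one | CC/C=C/CCCCCCCCCCCCCCC[C@]1(O2)CC(=O)C=C[C@H]1O[C@@H]2C(C)(C)C | intermediate
22 | (4R,5S)-4,5-dihydroxy-5-[(E)-nonadec-16-en-1-yl]cyclohex-2-en-1-one | CC/C=C/CCCCCCCCCCCCCCC[C@]1(O)CC(=O)C=C[C@H]1O | target

**Step count**

Total steps: 10. Longest linear sequence: 10 steps (1 → 22; compounds 3, 6, 10 and 16 are purchased).

**Steps most likely to fail**

Step 8 (Proposed new method). What may go wrong: Lewis acid-induced oligomerisation or acetal opening of the electron-rich dioxole before the cyclobutanone has opened; proton loss from the cation or O- instead of C-closure of the enolate; incomplete facial selectivity. The fallback supplies the same four-carbon unit in acyclic, stepwise form by known reactions; it sets out from 15 and comes back at 21. Lewis acid-catalysed addition of the dimethyl acetal 4,4-dimethoxybutan-2-one to the enol ether (Müller-Cunradi–Pieroh reaction; TMSOTf cat., CH2Cl2, −78 °C) should give, again anti to the tert-butyl group, the methoxy ketal 4-[(2S,4R)-2-tert-butyl-5-methoxy-5-[(E)-nonadec-16-en-1-yl]-1,3-dioxolan-4-yl]-4-methoxybutan-2-one F1. Kinetic enol silane formation at the methyl group (LDA, TMSCl, THF, −78 °C) gives the silyl enol ether F2. Intramolecular Mukaiyama-type addition to the oxocarbenium ion released from the ketal (TiCl4, CH2Cl2, −78 °C) closes the carbocycle cis to give the 7-methoxy analogue of 19, (2S,3aS,7aR)-2-tert-butyl-7-methoxy-3a-[(E)-nonadec-16-en-1-yl]tetrahydro-1,3-benzodioxol-5(4H)-one F3. Under the conditions of step 9 this passes through the silyl enol ether F4 to 21.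

Step 9. What may go wrong: loss of regiocontrol in the enolisation, so that the enol ether forms towards C4 and the acetal oxygen at C3a is expelled, followed by aromatisation. The fallback replaces regiocontrol of enolisation by leaving-group control; it sets out from 15 and comes back at 21. Step 8 is run with 3-[(4-methoxybenzyl)oxy]cyclobutan-1-one in place of 16 to give the 7-(4-methoxybenzyloxy) analogue of 19, F5. Oxidative ether cleavage (DDQ, CH2Cl2/pH 7 buffer) gives the β-hydroxy ketone (2S,3aS,7aR)-2-tert-butyl-7-hydroxy-3a-[(E)-nonadec-16-en-1-yl]tetrahydro-1,3-benzodioxol-5(4H)-one F6. Mesylation (MsCl, Et3N, CH2Cl2, 0 °C) gives the mesylate F7, which should eliminate in the same flask to 21, because a sulfonate leaves far faster than the β-acetal oxygen under these mild amine conditions (known for 3-hydroxy-4,5-O-alkylidene cyclohexanones).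

Step 10. What may go wrong: incomplete cleavage of the hindered tert-butyl acetal, or dehydration of the tertiary β-hydroxy enone to the dienone and on to the alkylhydroquinone under the Lewis or protic acid. The fallback masks the carbonyl while the acetal is hydrolysed; it sets out from 21 and comes back at 22. Luche reduction (NaBH4, CeCl3·7H2O, MeOH, −78 °C) gives the allylic alcohol (2S,3aS,7aR)-2-tert-butyl-3a-[(E)-nonadec-16-en-1-yl]-3a,4,5,7a-tetrahydro-1,3-benzodioxol-5-ol F8 (C5 epimers). Aqueous acid (2 M HCl, THF, 40 °C) then hydrolyses the acetal of this ketone-free compound to the triol (4R,5S)-5-[(E)-nonadec-16-en-1-yl]cyclohex-2-ene-1,4,5-triol F9. Oxidation with MnO2 (CH2Cl2, rt) should take the less hindered C1 allylic alcohol in preference to the C4 hydroxyl, which is flanked by the fully substituted C5, to give 22 from both C1 epimers.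

**Further compounds**

F1 | step 8 | 4-[(2S,4R)-2-tert-butyl-5-methoxy-5-[(E)-nonadec-16-en-1-yl]-1,3-dioxolan-4-yl]-4-methoxybutan-2-one (epimers at the two methoxy-bearing carbons) | CC/C=C/CCCCCCCCCCCCCCCC1(OC)O[C@@H](C(C)(C)C)O[C@@H]1C(OC)CC(C)=O
F2 | step 8 | (2S,4R)-2-tert-butyl-5-methoxy-4-[1-methoxy-3-(trimethylsilyloxy)but-3-en-1-yl]-5-[(E)-nonadec-16-en-1-yl]-1,3-dioxolane | CC/C=C/CCCCCCCCCCCCCCCC1(OC)O[C@@H](C(C)(C)C)O[C@@H]1C(OC)CC(=C)O[Si](C)(C)C
F3 | step 8 | (2S,3aS,7aR)-2-tert-butyl-7-methoxy-3a-[(E)-nonadec-16-en-1-yl]tetrahydro-1,3-benzodioxol-5(4H)-one (C7 epimers) | CC/C=C/CCCCCCCCCCCCCCC[C@]1(O2)CC(=O)CC(OC)[C@H]1O[C@@H]2C(C)(C)C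
F4 | step 8 | (2S,3aS,7aR)-2-tert-butyl-7-methoxy-3a-[(E)-nonadec-16-en-1-yl]-5-(trimethylsilyloxy)-3a,4,7,7a-tetrahydro-1,3-benzodioxole | CC/C=C/CCCCCCCCCCCCCCC[C@]1(O2)CC(O[Si](C)(C)C)=CC(OC)[C@H]1O[C@@H]2C(C)(C)C
F5 | step 9 | (2S,3aS,7aR)-2-tert-butyl-7-[(4-methoxybenzyl)oxy]-3a-[(E)-nonadec-16-en-1-yl]tetrahydro-1,3-benzodioxol-5(4H)-one (C7 epimers) | CC/C=C/CCCCCCCCCCCCCCC[C@]1(O2)CC(=O)CC(OCc3ccc(OC)cc3)[C@H]1O[C@@H]2C(C)(C)C
F6 | step 9 | (2S,3aS,7aR)-2-tert-butyl-7-hydroxy-3a-[(E)-nonadec-16-en-1-yl]tetrahydro-1,3-benzodioxol-5(4H)-one (C7 epimers) | CC/C=C/CCCCCCCCCCCCCCC[C@]1(O2)CC(=O)CC(O)[C@H]1O[C@@H]2C(C)(C)C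
F7 | step 9 | (2S,3aS,7aR)-2-tert-butyl-3a-[(E)-nonadec-16-en-1-yl]-5-oxohexahydro-1,3-benzodioxol-7-yl methanesulfonate (C7 epimers) | CC/C=C/CCCCCCCCCCCCCCC[C@]1(O2)CC(=O)CC(OS(C)(=O)=O)[C@H]1O[C@@H]2C(C)(C)C
F8 | step 10 | (2S,3aS,7aR)-2-tert-butyl-3a-[(E)-nonadec-16-en-1-yl]-3a,4,5,7a-tetrahydro-1,3-benzodioxol-5-ol (C5 epimers) | CC/C=C/CCCCCCCCCCCCCCC[C@]1(O2)CC(O)C=C[C@H]1O[C@@H]2C(C)(C)C
F9 | step 10 | (4R,5S)-5-[(E)-nonadec-16-en-1-yl]cyclohex-2-ene-1,4,5-triol (C1 epimers) | CC/C=C/CCCCCCCCCCCCCCC[C@]1(O)CC(O)C=C[C@H]1O
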